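## The problem

The target 18 is a benzophenone in which ring A (2-hydroxy-4,6-dimethoxyphenyl) is joined through the carbonyl carbon to C5 of a 7-hydroxy-2,2-dimethyl-2H-chromene. The carbonyl therefore lies between three ortho substituents: two oxygens on ring A and C4a on ring B.

Ring B is a 1,2,3,5-tetrasubstituted benzene with oxygen on C7 and C8a, the pyran carbon C4 on C4a, and the acyl carbon on C5. C5 is meta to both oxygens, so electrophilic substitution of a resorcinol cannot place the ketone. Pyran annulation onto a 5-substituted resorcinol tends to go to the carbon between the two oxygens rather than to C4a.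

The target has no stereocenter. Racemic carbinols and diastereomer mixtures are acceptable on the way, provided those carbons end as sp2 centres.

The sensitive groups are the 2H-chromene (a styrenic alkene and a tertiary allylic aryl ether, which rules out hydrogenolysis and hot acid) and the free phenols. In any precursor that holds the ketone at the alcohol level, the diarylcarbinol next to a 2,4,6-trioxygenated ring also ionizes very easily.

The feature that opens the chosen approach is that ring B is an orsellinate-type resorcinol. C4a–C8a–C8 correspond to the three central carbons of a 3-oxopentanedioate, and C7–C6–C5 correspond to the ester carbon, α carbon and β carbon of a but-2-ynoate. The carboxyl left on C4a is the future C4. For this polar assembly the carbon attached to C5 must be a carbinol: as a ketone it would turn the alkyne into an ynone and send the nucleophile to the wrong alkyne carbon.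

## Retrosynthesis

**18 from 17 (two O–C bonds).** The two free phenols are traced back to an aryl methyl ether on ring A and a MOM ether on C7–O in ketone 17. Ring A is carried as the symmetrical 2,4,6-trimethoxyphenyl group. A methyl ether survives the acid of step 4; a MOM ether on ring A would be lost there and would leave an ortho-hydroxybenzylic lactone that can open to a quinone methide under hydride or Grignard conditions. Because the two ortho methoxy groups are equivalent, chelation-directed cleavage next to the ketone has no regiochemical ambiguity. The forward step must remove one ortho methyl and the MOM group without opening the pyran.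

**17 from 16 from 15 (carbinol oxidation; O1–C2 bond).** The ketone is taken back to the diarylcarbinol 16. The pyran of 16 is opened by a retro-oxa-6π step to the ortho-quinone methide derived from triol 15. This forms the chromene directly at the alkene level. The neighbouring cut through a chroman-4-one would need a ketone reduction selective against the diaryl ketone, and would place a C4 carbinol beside a C5 ketone, which invites hemiketal and isobenzofuran formation. The forward reaction must dehydrate only the ortho-hydroxybenzylic, allylic carbinol under neutral conditions, leaving the acid-labile benzhydrol for a buffered oxidation.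

**15 from 13 and 14; 13 from 12; 12 from 11 (C4–C3 bond, then oxidation level and protection).** The alkenyl carbinol of 15 comes from addition of the Grignard reagent 14 to lactol 13, the masked salicylaldehyde. Lactol 13 is the partial reduction product of phthalide 12, and 12 is the mono-MOM ether of the dihydroxyphthalide 11. The MOM group is placed on the hydroxyl para to the lactone carbonyl (future C7–OH), so that the aldehyde in step 7 carries one phenoxide, not two. The hydroxyl ortho to the carbonyl (future C8a–OH) stays free because it is the oxygen that closes the pyran.

**11 from 9 (lactone C–O bond; C8–CO2H bond).** The two tert-butyl esters of 9 are identical in kind and differ only in position. Only the carboxyl on C4a has the carbinol carbon beside it and can become a phthalide. The carboxyl on C8 lies between two hydroxyls and leaves as CO2. One acid treatment therefore unmasks both carboxyls, ionizes the silyl carbinol into the lactone and sets up the decarboxylation. Phthalide 11 then has exactly the carbon count and substitution pattern of ring B, with C4 at the carboxyl level. The forward step needs lactonization to be faster than any decarboxylation at C4a.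

**9 from 5 and 6 (C4a–C5 and C8–C7 bonds; ring B).** Ring B is cut into the ynoate 5 and the keto diester 6. Compared with substitution chemistry on a preformed resorcinol, this fixes all four substituents of ring B by the way the ring is assembled. The precursors are an acyclic ynoate and a stock diester. The forward reaction needs conjugate addition β to the ester and ring closure through carbon.

**5 from 4 from 1 and 2 (O–Si bond; alkyne–carbinol bond).** The silyl ether 5 comes from carbinol 4, which is the adduct of lithiated methyl propiolate 1 with 2,4,6-trimethoxybenzaldehyde 2. This places the hindered aryl–carbon bond of the final ketone in the first step, on an aldehyde.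

## Roads not taken

**Alternative 1:** This road builds ring A. The cut is the bond from C1' to an oxygenated ortho carbon of ring A. The pyranone A1, a 4-hydroxy-2-pyranone carrying the ring B aryl ketone on a two-carbon arm, would be opened by Mg(OMe)2 in methanol to a chelated triketo ester. Its methylene next to the aryl ketone would then attack the ester carbonyl and close ring A as the acylphloroglucinol A2.
- Merits: the hindered diaryl ketone is never made by acylation; the symmetrical trihydroxy ring can be methylated twice with the chelated hydroxyl left free; no Lewis acid meets the chromene late in the route.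
- Weak points: it constructs the ring that can be bought. The difficult 5-acyl-7-oxy-2,2-dimethylchromene must already be present in A1, so the ring B regiochemistry is moved into the starting material and not solved. The triketo ester can also close by aldol condensation onto the aryl ketone to give a resorcylate. The methylation of A2 must stop at two groups.
- Comparison: Alternative 1 is ahead in the mildness of its last steps. The chosen plan sets against this that it makes ring B itself from three stock compounds with every substituent position fixed by construction.

**Alternative 2:** The cut is through the pyran bonds C4–C3 and O1–C2. The aldehyde A3 and the alkenylboronic acid A4 would condense under catalytic dibenzylamine: iminium formation, alkenyl transfer from boron to carbon (borono-Mannich), loss of the amine to an ortho-quinone methide, and oxa-6π closure to the iodochromene A5. The iodide would then be converted into an arylmagnesium species and added to the ring A aldehyde A6, followed by oxidation and deprotection.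
- Merits: the chromene forms in one operation, with its position set by the aldehyde; the sequence is shorter than the chosen route.
- Weak points: A3 is not a stock compound, and making it requires formylation next to iodine on an iodoresorcinol derivative, so ring B again depends on substitution selectivity. The condensation has to work on a 2,6-disubstituted aldehyde. The late C–C bond is formed at a carbon that becomes flanked by three ortho substituents, using an aryl metal that already carries the chromene.
- Comparison: Alternative 2 is better on step count and convergence, and its pyran closure is the same electrocyclization used here in step 8. The chosen plan sets against this that the bond to the future ketone carbon is made in step 1 on a simple aldehyde, and that the ring B pattern does not depend on directing effects.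

**Alternative 3:** The cut is through the two bonds that ring B makes at C5 (to the carbonyl) and at C4a (to C4). The iodide A7 would undergo oxidative addition to zerovalent palladium (from Pd(OAc)2 and tri(2-furyl)phosphine), norbornene insertion and ortho C–H palladation. The palladacycle would be acylated by the anhydride A8, norbornene would be extruded, and a Heck reaction with the allylic alcohol A9 would give the enone-free ketone A10. Acid would then remove the three MOM groups and close the pyran from the tertiary allylic alcohol.
- Merits: it is by far the shortest road; both carbon substituents of ring B are installed in one flask at positions set by the iodide; no redox changes are needed at the ketone carbon.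
- Weak points: ortho-acylation of such palladacycles is established for unhindered acyl donors, and A8 is 2,6-dioxygenated and electron-rich, which is the worst steric case; direct Heck coupling without acylation is the likely leak. The final acid step has to isomerize the E-alkene through an allyl cation before the phenol can close.
- Comparison: if its key step worked, Alternative 3 would be much shorter than the chosen plan. The chosen plan sets against this that every step is a reaction type with close precedent on comparable substrates and that no step rests on an untested steric combination.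

Key step: step 3

Remark: all chiral intermediates are racemic or mixtures of diastereomers; their stereogenic carbons become sp2 centres in steps 8 and 9.

Step 1
Reactants: 1 methyl propiolate (methyl prop-2-ynoate); 2 2,4,6-trimethoxybenzaldehyde
Product: 4 methyl 4-hydroxy-4-(2,4,6-trimethoxyphenyl)but-2-ynoate (racemic), via methyl 3-lithioprop-2-ynoate 3 (not isolated)
Conditions: 1, LiN(SiMe3)2, THF, −78 °C; then 2, −78 °C; AcOH quench at −78 °C
Reagents that add atoms: none
Why: 1,2-Addition of a lithium acetylide to an aldehyde; the propiolate anion is kept at −78 °C to prevent self-condensation, and the cold acidic quench prevents retro-addition from the electron-rich aldehyde adduct. The carbinol centre forms racemic and is later oxidized.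

Step 2
Reactants: 4 methyl 4-hydroxy-4-(2,4,6-trimethoxyphenyl)but-2-ynoate
Product: 5 methyl 4-[(tert-butyldimethylsilyl)oxy]-4-(2,4,6-trimethoxyphenyl)but-2-ynoate (racemic)
Conditions: TBSOTf, 2,6-lutidine, CH2Cl2, −78 °C
Reagents that add atoms: tert-butyldimethylsilyl trifluoromethanesulfonate, CC(C)(C)[Si](C)(C)OS(=O)(=O)C(F)(F)F
Why: Silylation of a hindered secondary alcohol with a silyl triflate and a hindered pyridine base; the non-nucleophilic base avoids conjugate addition to the ynoate and the amine-induced isomerization of 4-hydroxy-ynoates to 4-oxo-enoates. The silyl ether blocks butenolide formation in step 3.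

Step 3
Reactants: 5 methyl 4-[(tert-butyldimethylsilyl)oxy]-4-(2,4,6-trimethoxyphenyl)but-2-ynoate; 6 di-tert-butyl 3-oxopentanedioate
Product: 9 di-tert-butyl 6-{[(tert-butyldimethylsilyl)oxy](2,4,6-trimethoxyphenyl)methyl}-2,4-dihydroxybenzene-1,3-dicarboxylate (racemic), via sodium enolate of the keto diester 7 (not isolated), via open-chain Michael adduct 8 (not isolated)
Conditions: 6, NaH (2.2 equiv), THF, 0 °C; then 5, 0 → 60 °C; 1 M HCl
Reagents that add atoms: none
Why: The enolate 7 adds to the β carbon of ynoate 5 (C4a–C5 bond), and the resulting vinyl anion is protonated by the remaining doubly activated C–H to give 8 as a delocalized anion in which the enoate geometry can equilibrate. The second α carbon, deprotonated by the second equivalent of NaH, then attacks the methyl ester (C8–C7 bond); loss of methoxide and double enolization give the resorcinol. The closest known reaction type is the Michael–Dieckmann benzannulation of 3-oxopentanedioate esters with alk-2-ynoates to 2,4-dihydroxyisophthalates. Ring B closes by a 6-exo-trig acyl substitution that aromatization makes irreversible. No stereocenter is formed and the existing silyl carbinol is untouched. The step needs addition β to the ester, which is secured because the carbon next to the alkyne is an sp3 silyloxy carbinol and the ester is the only acceptor. It also needs closure through carbon and not through enolate oxygen (which would give a 2-pyranone), which is secured by the second acidic methylene of the symmetrical dinucleophile and by the aromatic product. The tert-butyl esters are poor acyl acceptors, so only the methyl ester is attacked; if base isomerizes 5 to its allenoate, addition to the central carbon leads to a ring tautomer that aromatizes to the same product.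

Step 4
Reactants: 9 di-tert-butyl 6-{[(tert-butyldimethylsilyl)oxy](2,4,6-trimethoxyphenyl)methyl}-2,4-dihydroxybenzene-1,3-dicarboxylate
Product: 11 5,7-dihydroxy-3-(2,4,6-trimethoxyphenyl)-2-benzofuran-1(3H)-one (racemic), via phthalide carboxylic acid 10 (not isolated)
Conditions: CF3CO2H–CH2Cl2 (1:4), 0 °C → rt; evaporate; then dioxane–H2O, 100 °C
Reagents that add atoms: none
Why: Acidolysis of the tert-butyl esters (loss of isobutene) and ionization of the doubly activated benzhydryl silyl ether, with capture of the cation by the adjacent carboxyl (5-exo), give the 3-arylphthalide, the known thermodynamic sink for such systems. The remaining 2,6-dihydroxybenzoic acid in 10 then undergoes thermal protodecarboxylation by ipso protonation, while the lactone carboxyl cannot. The methyl ethers of ring A are inert to this acid.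

Step 5
Reactants: 11 5,7-dihydroxy-3-(2,4,6-trimethoxyphenyl)-2-benzofuran-1(3H)-one
Product: 12 7-hydroxy-5-(methoxymethoxy)-3-(2,4,6-trimethoxyphenyl)-2-benzofuran-1(3H)-one (racemic)
Conditions: MOMCl (1.1 equiv), i-Pr2NEt, CH2Cl2, 0 °C
Reagents that add atoms: chloromethyl methyl ether, COCCl
Why: O-Alkylation of the more acidic hydroxyl para to the lactone carbonyl; the hydroxyl ortho to the carbonyl is hydrogen-bonded and reacts later, a selectivity established for 5,7-dihydroxyphthalides.

Step 6
Reactants: 12 7-hydroxy-5-(methoxymethoxy)-3-(2,4,6-trimethoxyphenyl)-2-benzofuran-1(3H)-one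
Product: 13 5-(methoxymethoxy)-3-(2,4,6-trimethoxyphenyl)-1,3-dihydro-2-benzofuran-1,7-diol (lactol, mixture of diastereomers)
Conditions: i-Bu2AlH (2.5 equiv), CH2Cl2, −78 °C; aq potassium sodium tartrate
Reagents that add atoms: none
Why: Partial reduction of a lactone to a lactol; the first equivalent is consumed by the phenol, and the tetrahedral aluminate of the five-membered ring is stable at −78 °C, so reduction stops at the aldehyde level.

Step 7
Reactants: 13 5-(methoxymethoxy)-3-(2,4,6-trimethoxyphenyl)-1,3-dihydro-2-benzofuran-1,7-diol; 14 (2-methylprop-1-en-1-yl)magnesium bromide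
Product: 15 3-[hydroxy(2,4,6-trimethoxyphenyl)methyl]-2-(1-hydroxy-3-methylbut-2-en-1-yl)-5-(methoxymethoxy)phenol (mixture of diastereomers)
Conditions: 14 (4 equiv), THF, 0 °C; cold aq NH4Cl; used crude
Reagents that add atoms: none
Why: Grignard addition to a lactol through its ring-opened hydroxy aldehyde (a magnesium salicylaldehyde chelate); two equivalents are consumed by the acidic hydroxyls. The new carbinol centre is uncontrolled and is removed in step 8.

Step 8
Reactants: 15 3-[hydroxy(2,4,6-trimethoxyphenyl)methyl]-2-(1-hydroxy-3-methylbut-2-en-1-yl)-5-(methoxymethoxy)phenol
Product: 16 [7-(methoxymethoxy)-2,2-dimethyl-2H-chromen-5-yl](2,4,6-trimethoxyphenyl)methanol (racemic)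
Conditions: PhMe, 90 °C
Reagents that add atoms: none
Why: Thermal dehydration of the ortho-hydroxybenzylic, allylic carbinol to an ortho-quinone methide, followed by oxa-6π electrocyclization; this is the known route from salicylaldehyde–alkenyl Grignard adducts to 2H-chromenes. Neutral conditions leave the benzhydrol un-ionized, and any cyclic ether formed by capture of the quinone methide by that hydroxyl is itself an ortho-hydroxybenzyl ether that can reopen.

Step 9
Reactants: 16 [7-(methoxymethoxy)-2,2-dimethyl-2H-chromen-5-yl](2,4,6-trimethoxyphenyl)methanol
Product: 17 [7-(methoxymethoxy)-2,2-dimethyl-2H-chromen-5-yl](2,4,6-trimethoxyphenyl)methanone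
Conditions: Dess–Martin periodinane, pyridine, CH2Cl2, 0 °C → rt
Reagents that add atoms: none
Why: Dess–Martin oxidation of a hindered, doubly benzylic secondary alcohol; pyridine buffers the acetic acid that would otherwise ionize the carbinol, and the chromene alkene is inert to the reagent.

Step 10
Reactants: 17 [7-(methoxymethoxy)-2,2-dimethyl-2H-chromen-5-yl](2,4,6-trimethoxyphenyl)methanone
Product: 18 (2-hydroxy-4,6-dimethoxyphenyl)(7-hydroxy-2,2-dimethyl-2H-chromen-5-yl)methanone
Conditions: BCl3 (3.5 equiv), CH2Cl2, −78 → 0 °C; aq NaHCO3
Reagents that add atoms: none
Why: BCl3 cleaves the MOM acetal and, through a six-membered chelate with the ketone, one ortho methyl ether of ring A. The two ortho methoxy groups are equivalent, the boron chelate formed after the first cleavage deactivates the carbonyl toward a second, and the para methoxy group and ring B offer no chelation site.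

## Compound list

1 | methyl propiolate (methyl prop-2-ynoate) | C#CC(=O)OC | starting material
2 | 2,4,6-trimethoxybenzaldehyde | COc1cc(OC)c(C=O)c(OC)c1 | starting material
3 | methyl 3-lithioprop-2-ynoate | [Li]C#CC(=O)OC | intermediate
4 | methyl 4-hydroxy-4-(2,4,6-trimethoxyphenyl)but-2-ynoate (racemic) | COC(=O)C#CC(O)c1c(OC)cc(OC)cc1OC | intermediate
5 | methyl 4-[(tert-butyldimethylsilyl)oxy]-4-(2,4,6-trimethoxyphenyl)but-2-ynoate (racemic) | COC(=O)C#CC(O[Si](C)(C)C(C)(C)C)c1c(OC)cc(OC)cc1OC | intermediate
6 | di-tert-butyl 3-oxopentanedioate | CC(C)(C)OC(=O)CC(=O)CC(=O)OC(C)(C)C | starting material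
7 | sodium 1,5-di-tert-butoxy-1,5-dioxopent-2-en-3-olate (sodium enolate of 6) | [Na+].CC(C)(C)OC(=O)C=C([O-])CC(=O)OC(C)(C)C | intermediate
8 | di-tert-butyl 2-{1-[(tert-butyldimethylsilyl)oxy]-4-methoxy-4-oxo-1-(2,4,6-trimethoxyphenyl)but-2-en-2-yl}-3-oxopentanedioate (alkene isomers, present as its sodium enolate) | COC(=O)C=C(C(O[Si](C)(C)C(C)(C)C)c1c(OC)cc(OC)cc1OC)C(C(=O)OC(C)(C)C)C(=O)CC(=O)OC(C)(C)C | intermediate
9 | di-tert-butyl 6-{[(tert-butyldimethylsilyl)oxy](2,4,6-trimethoxyphenyl)methyl}-2,4-dihydroxybenzene-1,3-dicarboxylate (racemic) | CC(C)(C)OC(=O)c1c(O)cc(C(O[Si](C)(C)C(C)(C)C)c2c(OC)cc(OC)cc2OC)c(C(=O)OC(C)(C)C)c1O | intermediate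
10 | 4,6-dihydroxy-3-oxo-1-(2,4,6-trimethoxyphenyl)-1,3-dihydro-2-benzofuran-5-carboxylic acid (racemic) | COc1cc(OC)c(C2OC(=O)c3c2cc(O)c(C(=O)O)c3O)c(OC)c1 | intermediate
11 | 5,7-dihydroxy-3-(2,4,6-trimethoxyphenyl)-2-benzofuran-1(3H)-one (racemic) | COc1cc(OC)c(C2OC(=O)c3c2cc(O)cc3O)c(OC)c1 | intermediate
12 | 7-hydroxy-5-(methoxymethoxy)-3-(2,4,6-trimethoxyphenyl)-2-benzofuran-1(3H)-one (racemic) | COCOc1cc(O)c2C(=O)OC(c3c(OC)cc(OC)cc3OC)c2c1 | intermediate
13 | 5-(methoxymethoxy)-3-(2,4,6-trimethoxyphenyl)-1,3-dihydro-2-benzofuran-1,7-diol (mixture of diastereomers) | COCOc1cc(O)c2C(O)OC(c3c(OC)cc(OC)cc3OC)c2c1 | intermediate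
14 | (2-methylprop-1-en-1-yl)magnesium bromide | CC(C)=C[Mg]Br | starting material
15 | 3-[hydroxy(2,4,6-trimethoxyphenyl)methyl]-2-(1-hydroxy-3-methylbut-2-en-1-yl)-5-(methoxymethoxy)phenol (mixture of diastereomers) | COCOc1cc(O)c(C(O)C=C(C)C)c(C(O)c2c(OC)cc(OC)cc2OC)c1 | intermediate
16 | [7-(methoxymethoxy)-2,2-dimethyl-2H-chromen-5-yl](2,4,6-trimethoxyphenyl)methanol (racemic) | COCOc1cc(C(O)c2c(OC)cc(OC)cc2OC)c2C=CC(C)(C)Oc2c1 | intermediate
17 | [7-(methoxymethoxy)-2,2-dimethyl-2H-chromen-5-yl](2,4,6-trimethoxyphenyl)methanone | COCOc1cc(C(=O)c2c(OC)cc(OC)cc2OC)c2C=CC(C)(C)Oc2c1 | intermediate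
18 | (2-hydroxy-4,6-dimethoxyphenyl)(7-hydroxy-2,2-dimethyl-2H-chromen-5-yl)methanone | COc1cc(O)c(C(=O)c2cc(O)cc3c2C=CC(C)(C)O3)c(OC)c1 | target

## Step count and least certain steps

Total step count: 10. Longest linear sequence: 10 steps (from 1 and 2 to 18); 6 enters at step 3 and 14 at step 7.

**Step 3 (key step).** The β carbon of 5 carries a bulky silyloxy(aryl)methyl group, so conjugate addition may be slow. That leaves time for base-induced oligomerization of the ynoate, or for closure of the adduct through enolate oxygen onto the ester.
Fallback (sets out from 6, returns at 10): ring A is attached after the annulation and not carried through it. The small acetal ynoate methyl 4,4-diethoxybut-2-ynoate F1 is made from purchased 3,3-diethoxyprop-1-yne by lithiation with n-BuLi and acylation with methyl chloroformate. It undergoes the same Michael–Dieckmann sequence with 6 and NaH, with no steric hindrance at the β carbon, and gives di-tert-butyl 6-(diethoxymethyl)-2,4-dihydroxybenzene-1,3-dicarboxylate F2. Aqueous CF3CO2H unmasks the aldehyde and both acids to the pseudo-acid 1,4,6-trihydroxy-3-oxo-1,3-dihydro-2-benzofuran-5-carboxylic acid F3. In the same medium F3 condenses with 1,3,5-trimethoxybenzene by Friedel–Crafts hydroxyalkylation and lactonization, the standard route to 3-arylphthalides, and gives 10. Heating as in step 4 then leads to 11.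

**Step 4.** The tert-butyl cations released by acidolysis may alkylate the very electron-rich ring A, and prolonged exposure to strong acid may cleave the aryl–carbinol bond by ipso protonation. The decarboxylation may also be slow, because the lactone carbonyl is meta to the carboxyl-bearing carbon.
Fallback (sets out from 9, returns at 11): the three events are separated and no free carbocation is generated in solution. Bu4NF in THF removes the silyl group, and the alkoxide closes onto the adjacent tert-butyl ester by 5-exo-trig transesterification to give tert-butyl 4,6-dihydroxy-3-oxo-1-(2,4,6-trimethoxyphenyl)-1,3-dihydro-2-benzofuran-5-carboxylate F4. Silica gel in refluxing toluene then cleaves the remaining tert-butyl ester with loss of gaseous isobutene, and the acid 10 so formed decarboxylates at that temperature to 11.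

**Step 8.** The quinone methide may be captured irreversibly by the neighbouring benzhydrol hydroxyl to give a 1,3-dihydroisobenzofuran, or traces of acid may ionize the benzhydrol and start cationic cyclization onto the new alkene.
Fallback (sets out from 15, returns at 17): the pyran is closed at the ketone level and the alkene is made by reduction of an enol triflate. MnO2 in CH2Cl2 oxidizes both carbinols of 15, and K2CO3 in methanol closes the ortho-hydroxyaryl enone by oxa-Michael addition to 7-(methoxymethoxy)-2,2-dimethyl-5-(2,4,6-trimethoxybenzoyl)-2,3-dihydro-4H-chromen-4-one F5. Only the chromanone carbonyl is enolizable, so KN(SiMe3)2 and N-phenylbis(trifluoromethanesulfonimide) give 7-(methoxymethoxy)-2,2-dimethyl-5-(2,4,6-trimethoxybenzoyl)-2H-chromen-4-yl trifluoromethanesulfonate F6 without touching the diaryl ketone. Pd(OAc)2, PPh3, Et3N and HCO2H in DMF then reduce the enol triflate to 17.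

**Step 10.** BCl3 may coordinate to the pyran oxygen and ionize the tertiary allylic C2–O1 bond, or the HCl formed may add to the styrenic alkene. A second ortho demethylation is possible if the mixture is warmed too far.
Fallback (sets out from 17, returns at 18): the two ethers are removed in separate operations that use no boron halide. Dilute HCl in methanol hydrolyses the MOM acetal to (7-hydroxy-2,2-dimethyl-2H-chromen-5-yl)(2,4,6-trimethoxyphenyl)methanone F7. MgI2·OEt2 in warm toluene–THF then cleaves one ortho methyl ether through a magnesium chelate, with iodide as the nucleophile, and gives 18.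

## Further compounds

F1 | step 3 | methyl 4,4-diethoxybut-2-ynoate | CCOC(OCC)C#CC(=O)OC
F2 | step 3 | di-tert-butyl 6-(diethoxymethyl)-2,4-dihydroxybenzene-1,3-dicarboxylate | CCOC(OCC)c1cc(O)c(C(=O)OC(C)(C)C)c(O)c1C(=O)OC(C)(C)C
F3 | step 3 | 1,4,6-trihydroxy-3-oxo-1,3-dihydro-2-benzofuran-5-carboxylic acid (racemic) | O=C(O)c1c(O)cc2C(O)OC(=O)c2c1O
F4 | step 4 | tert-butyl 4,6-dihydroxy-3-oxo-1-(2,4,6-trimethoxyphenyl)-1,3-dihydro-2-benzofuran-5-carboxylate (racemic) | COc1cc(OC)c(C2OC(=O)c3c2cc(O)c(C(=O)OC(C)(C)C)c3O)c(OC)c1
F5 | step 8 | 7-(methoxymethoxy)-2,2-dimethyl-5-(2,4,6-trimethoxybenzoyl)-2,3-dihydro-4H-chromen-4-one | COCOc1cc(C(=O)c2c(OC)cc(OC)cc2OC)c2C(=O)CC(C)(C)Oc2c1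
F6 | step 8 | 7-(methoxymethoxy)-2,2-dimethyl-5-(2,4,6-trimethoxybenzoyl)-2H-chromen-4-yl trifluoromethanesulfonate | COCOc1cc(C(=O)c2c(OC)cc(OC)cc2OC)c2C(OS(=O)(=O)C(F)(F)F)=CC(C)(C)Oc2c1
F7 | step 10 | (7-hydroxy-2,2-dimethyl-2H-chromen-5-yl)(2,4,6-trimethoxyphenyl)methanone | COc1cc(OC)c(C(=O)c2cc(O)cc3OC(C)(C)C=Cc23)c(OC)c1
A1 | alternative 1 | 4-hydroxy-6-{2-[7-(methoxymethoxy)-2,2-dimethyl-2H-chromen-5-yl]-2-oxoethyl}-2H-pyran-2-one | O=C(Cc1cc(O)cc(=O)o1)c1cc(OCOC)cc2OC(C)(C)C=Cc12
A2 | alternative 1 | [7-(methoxymethoxy)-2,2-dimethyl-2H-chromen-5-yl](2,4,6-trihydroxyphenyl)methanone | O=C(c1c(O)cc(O)cc1O)c1cc(OCOC)cc2OC(C)(C)C=Cc12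
A3 | alternative 2 | 2,4-dihydroxy-6-iodobenzaldehyde | O=Cc1c(O)cc(O)cc1I
A4 | alternative 2 | (2-methylprop-1-en-1-yl)boronic acid | CC(C)=CB(O)O
A5 | alternative 2 | 5-iodo-2,2-dimethyl-2H-chromen-7-ol | CC1(C)C=Cc2c(I)cc(O)cc2O1
A6 | alternative 2 | 2,4-dimethoxy-6-(methoxymethoxy)benzaldehyde | COCOc1cc(OC)cc(OC)c1C=O
A7 | alternative 3 | 1-iodo-2,4-bis(methoxymethoxy)benzene | COCOc1ccc(I)c(OCOC)c1
A8 | alternative 3 | 2,4-dimethoxy-6-(methoxymethoxy)benzoic anhydride | COCOc1cc(OC)cc(OC)c1C(=O)OC(=O)c1c(OC)cc(OC)cc1OCOC
A9 | alternative 3 | 2-methylbut-3-en-2-ol | C=CC(C)(C)O
A10 | alternative 3 | [2,4-dimethoxy-6-(methoxymethoxy)phenyl]{2-[(E)-3-hydroxy-3-methylbut-1-en-1-yl]-3,5-bis(methoxymethoxy)phenyl}methanone | COCOc1cc(OC)cc(OC)c1C(=O)c1cc(OCOC)cc(OCOC)c1/C=C/C(C)(C)O
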